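**Assumption:** the hindered biaryl axis between C3 of unit 1 and ring E carries no descriptor in the target and is treated as stereochemically undefined, so the route has no stereochemical task. Rings A/C/B belong to the 7-methoxy unit 1, rings D/F to the 5,7-dihydroxy unit 2, and ring E is the shared anisole ring.

## Structural features

The target is a carbon-linked biflavonoid built from six rings. Unit 1 is a chromone (benzo ring A, pyranone ring C) with 5-OH and 7-OMe, a 4-hydroxyphenyl group (ring B) on C2 and the anisole ring E on C3. Unit 2 is a 5,7-dihydroxychromone (benzo ring D, pyranone ring F) whose C2 sits on ring E para to the ring E methoxy group, so ring E is at once the 3-aryl group of unit 1 and the 2-aryl group of unit 2. There is no stereocentre, hence no adjacent stereocentres; the only stereo element is the undefined C3–ring E axis. The fragile groups are four free phenols (two chelated peri to a carbonyl), two γ-pyranones that can open at C2 under hot alkali, and two aryl methyl ethers (O7 of unit 1, ring E) that must outlive removal of every other O-protecting group. The real difficulty is ring C: C2 and C3 both carry aryl groups, the ring is crowded, and ring B and ring E must end up on the right carbons. The key step reads the C2=C3 bond, with ring B on C2 and ring E on C3, as a masked 1,2-diarylethyne, and reads C4 with C4a, C8a and O1 as a masked 2-methoxybenzoyl cation. Because ring B is a para-oxygenated donor ring and ring E can be made an acceptor ring, the alkyne is polarised in the sense that sends C4 to C3 and O1 to C2. Re-deriving the atom mapping from the target shows that a ring E carrying the carboxyl para and the alkyne ortho to its oxygen reproduces the ring E pattern of the target, and no structure needed correction.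

## Logic of the disconnections

**19 to 18.** The cuts are three O–isopropyl bonds (ring B oxygen, O5 and O7 of unit 2) and the O5–CH3 bond of unit 1. Cutting here unmasks all four phenols in the last operation, so every earlier base-mediated step works on a compound without acidic OH groups. The forward step must tell secondary alkyl ethers and a carbonyl-chelated methyl ether from the two non-chelated methyl ethers.

**18 to 16 (through 17).** The cuts are O1–C2 and C2–C3 of ring F. C3 of unit 2 is unsubstituted, which is the classical enolate acyl-transfer pattern. Unit 2 shrinks to an aryl ester. The forward step needs an enolate in the presence of ring C, which has no acidic hydrogen, and an acid dehydration that spares isopropyl ethers.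

**16 to 13 and 15.** The cut is the ester C(=O)–O bond. It divides the molecule convergently into the complete unit 1/ring E acid and a C8 acetophenone block. The forward step must acylate a hydrogen-bonded, flanked phenol.

**15 to 14.** Two O–isopropyl bonds are cut. The forward alkylation must stop at the chelated ortho hydroxyl.

**13 to 10 (through 11 and 12).** The ring E O–CH3 bond is cut and the acid is traced to a methyl ester, so the ring E oxygen becomes an arenesulfonate. The reason lies one step further back: during ring C construction this oxygen must be non-nucleophilic and ring E electron-poor. The forward S–O cleavage and methylation must be tolerated by the pyranone.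

**10 to 9 and 7 (key cut).** The C3–C4 and O1–C2 bonds of ring C are cut. This removes the crowded ring in one move and leaves a diarylalkyne and a symmetric aroyl chloride. The forward step must acylate the alkyne carbon that bears ring E and close the ring through a ring A methoxy oxygen only. The design of 7 is kept as it stands because each spectator group has a job:
- The tosylate blocks benzofuran closure and deactivates ring E; a methyl ether or an acyloxy group would take part in the cyclisation.
- The methyl ester deactivates ring E and later becomes C2 of unit 2.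
- The isopropyl ether keeps ring B a strong donor, survives alkali, and falls to BCl3 at the end.

**9 to 8.** The C–Cl bond is traced to the acid, a one-step activation.

**7 to 6 and 4.** The C(sp)–C(sp2) bond between the alkyne and ring E is cut. It places the two different aryl groups on the alkyne without ambiguity. The forward coupling must react at C–I and leave the sulfonate alone, and the phenol must already be masked or it would cyclise onto the alkyne.

**6 to 5, and 4 to 2 to 1 (through 3).** The cuts are the O–S bond, the C(sp)–C(sp2) bond to ring B and one O–isopropyl bond. All lead to commercial iodophenols by routine steps.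

## Other disconnections considered

**Alternative 1:** Both pyranone rings are cut at once at their C2–C3 and O1–C2 bonds. This leads to the bis(aryl ester) A1, a deoxybenzoin whose ring A phenol carries the 4-benzyloxybenzoyl group and whose ring E carboxyl is esterified with 2-acetyl-3,5-bis(benzyloxy)phenol. In the forward step, excess LiN(SiMe3)2 would form the benzylic enolate (C3 of unit 1) and the methyl ketone enolate (C3 of unit 2). Each would take the neighbouring aroyl group, and TsOH would then close rings C and F to give the tetrabenzyl ether A2; hydrogenolysis would finish.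
- In its favour: four bonds and two rings form in one flask, which is better per step than the chosen key step. The positions of ring B (C2) and ring E (C3) are fixed by connectivity, so there is no regiochemical question; on this point it is better than the chosen plan. The hydrogenolytic finish needs no discrimination among methyl ethers, which is also better than the BCl3 finish.
- Against it here: ring A of A1 needs three different oxygen substituents (methyl, benzyl, aroyl), so the selectivity problem moves to the phloroglucinol stage. Ring E must carry a differentiated arylacetyl and benzoyl function. C-acylation at a benzylic carbon to make a 2-aryl-1,3-diketone is slower than at a methyl ketone, so one half may rearrange and the other not, or the acyl groups may scramble between phenoxides.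
- Comparison: the ring F half is mechanistically identical to steps 10 and 11 of the chosen plan and equally reliable. The ring C half is less general than the acylium route. The total step count is expected to be equal or longer because A1 is costly to assemble.

**Alternative 2:** One carbon–carbon bond of ring D is cut, from C4a of unit 2 to a neighbouring oxygen-bearing carbon. Ring D unravels into the 3,5,7-trioxo-8-enoate A3. In the forward step, Mg(OMe)2 or methanolic KOH would make the C6 carbanion attack the ester carbonyl, and enolisation would give the 2',4',6'-trihydroxychalcone A4. Oxidative cyclisation (I2, DMSO) and debenzylation would follow.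
- In its favour: ring D is made with its three oxygens in place and needs no protecting group, which is better than the chosen plan for that ring. It avoids an aryl ester under strong base.
- Against it here: it builds the one ring that can be bought (phloroacetophenone) and leaves the crowded ring C to some other method. A3 is a labile poly-β-carbonyl chain with competing modes (pyranone lactonisation, aldol closure to a resorcylate, conjugate addition of methoxide to the enone). After A4 another oxidation is needed to make ring F.
- Comparison: it offers nothing for the regiochemistry of ring C, its cyclisation is less controlled than the electronically biased acylium addition, and it is clearly longer. It equals the chosen plan only in the reliability of the final chalcone-to-flavone oxidation compared with the cyclodehydration.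

**Alternative 3:** Ring C is cut at O1–C8a and C4–C4a. This leads to the Perkin acid A5 and the silylaryl triflate A6. In the forward step, CsF would release 3,5-dimethoxybenzyne; the carboxylate oxygen would add at the aryne carbon remote from the methoxy group, the aryl anion would take the acyl carbon, and the phenoxide would add to the enone to give the racemic trans chromanone A7. Dehydrogenation (for example DDQ) would then be needed before unit 2 is built as in the chosen plan.
- In its favour: the assignment of ring B to C2 and ring E to C3 is fixed by A5, which is better than relying on alkyne polarisation. No cation is involved, so ring E can carry its methoxy group from the start and the tosylate detour (steps 3, 7 and half of step 8) disappears, also better. Fluoride conditions spare all ethers.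
- Against it here: A6 needs several steps, whereas 9 needs one. The carboxylate is a weak aryne nucleophile and the acyl shift must beat protonation. The oxa-Michael closure onto an α,β-diaryl enone is hindered and reversible. Two stereocentres are made only to be destroyed in an added oxidation step.
- Comparison: the structural logic is equal or better, the mechanism is less secure for this crowded acid, and the step count is expected to be about equal once A6 and the dehydrogenation are counted.

Key step: step 6

## Route

Step 1
Reactants: 1 4-iodophenol
Product: 2 1-iodo-4-isopropoxybenzene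
Conditions: 2-bromopropane, K2CO3, DMF, 60 °C
Reagents that add atoms: 2-bromopropane, CC(C)Br
Why: Williamson ether synthesis; the phenoxide displaces bromide in a polar aprotic solvent and the aryl iodide is inert under these conditions.

Step 2
Reactants: 2 1-iodo-4-isopropoxybenzene
Product: 4 1-ethynyl-4-isopropoxybenzene, via silylalkyne 3 (not isolated)
Conditions: trimethylsilylacetylene, PdCl2(PPh3)2 (2 mol %), CuI (4 mol %), Et3N, THF, rt; then K2CO3 (cat.), MeOH, rt
Reagents that add atoms: trimethylsilylacetylene, C#C[Si](C)(C)C
Why: Sonogashira coupling of an aryl iodide with a silyl-capped acetylene, followed by carbonate-catalysed methanolysis of the C–Si bond; the crude silylalkyne can be desilylated directly after filtration.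

Step 3
Reactants: 5 methyl 4-hydroxy-3-iodobenzoate
Product: 6 methyl 3-iodo-4-(tosyloxy)benzoate
Conditions: TsCl, Et3N, DMAP (cat.), CH2Cl2, 0 °C to rt
Reagents that add atoms: p-toluenesulfonyl chloride, Cc1ccc(cc1)S(Cl)(=O)=O
Why: O-sulfonylation of a phenol; the tosylate prevents cyclisation of the ortho oxygen onto the alkyne in steps 4 and 6 and keeps ring E electron-poor.

Step 4
Reactants: 6 methyl 3-iodo-4-(tosyloxy)benzoate; 4 1-ethynyl-4-isopropoxybenzene
Product: 7 methyl 3-[(4-isopropoxyphenyl)ethynyl]-4-(tosyloxy)benzoate
Conditions: PdCl2(PPh3)2 (2 mol %), CuI (4 mol %), Et3N, THF (degassed), rt to 40 °C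
Reagents that add atoms: none
Why: Sonogashira coupling; zerovalent palladium inserts into the electron-poor C–I bond far faster than into the aryl sulfonate C–O bond, so the tosylate is a spectator.

Step 5
Reactants: 8 2,4,6-trimethoxybenzoic acid
Product: 9 2,4,6-trimethoxybenzoyl chloride
Conditions: (COCl)2, DMF (cat.), CH2Cl2, 0 °C to rt; evaporate, use crude at once
Reagents that add atoms: oxalyl chloride, ClC(=O)C(Cl)=O
Why: Acid chloride formation through the chloroiminium (Vilsmeier-type) activator; low temperature and prompt removal of HCl limit protodecarboxylation of the electron-rich acid.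

Step 6
Reactants: 9 2,4,6-trimethoxybenzoyl chloride; 7 methyl 3-[(4-isopropoxyphenyl)ethynyl]-4-(tosyloxy)benzoate
Product: 10 methyl 3-[2-(4-isopropoxyphenyl)-5,7-dimethoxy-4-oxo-4H-chromen-3-yl]-4-(tosyloxy)benzoate
Conditions: SnCl4 (1.5 equiv), CH2Cl2, 0 °C to rt
Reagents that add atoms: none
Why: This is a domino Friedel-Crafts acylation of an alkyne followed by demethylative oxa-cyclisation, a known way from 2-methoxybenzoyl chlorides and internal alkynes to 2,3-disubstituted chromones. SnCl4 abstracts chloride from 9 to give the 2,4,6-trimethoxybenzoyl cation, whose linear acylium carbon (future C4) is not shielded by the two ortho methoxy groups. It should bond to the alkyne carbon attached to ring E (future C3), because the positive charge then develops on the carbon attached to ring B (future C2), where the para isopropoxy group delocalises it as a quinoid oxocarbenium ion; the opposite sense would put the charge next to a ring deactivated by an ester and a sulfonate. An ortho methoxy oxygen of ring A (future O1) then captures the vinyl cation in a 6-endo-dig closure (or by 6-endo-trig addition-elimination if chloride has first capped the cation as a β-chlorovinyl ketone) to give a methyloxonium ion, and chloride removes the methyl group as CH3Cl, which returns SnCl4 and makes the sequence irreversible. The two ortho methoxy groups of 9 are equivalent, so the closure has no regiochemical choice, and the remaining two become the 5- and 7-methoxy groups. Chemoselectivity requires the ring E oxygen to be a non-nucleophile, and as a sulfonate it cannot form the five-membered benzofuran oxonium ion that an ortho methoxy group would allow. No stereocentre is formed; the only selectivity at stake is the site of acylation, and the donor/acceptor bias built into 7 secures it.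

Step 7
Reactants: 10 methyl 3-[2-(4-isopropoxyphenyl)-5,7-dimethoxy-4-oxo-4H-chromen-3-yl]-4-(tosyloxy)benzoate
Product: 11 4-hydroxy-3-[2-(4-isopropoxyphenyl)-5,7-dimethoxy-4-oxo-4H-chromen-3-yl]benzoic acid
Conditions: KOH (5 equiv), MeOH/THF/H2O, 50 °C; then aq. HCl to pH 2
Reagents that add atoms: potassium hydroxide, [K+].[OH-]
Why: Hydroxide attacks sulfur of the aryl tosylate (S–O cleavage, helped by the para carboxyl making the phenoxide a good leaving group) and saponifies the methyl ester; the donor-substituted 2-aryl pyranone is expected to resist attack at C2 at this temperature, and the product is isolated by acidification.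

Step 8
Reactants: 11 4-hydroxy-3-[2-(4-isopropoxyphenyl)-5,7-dimethoxy-4-oxo-4H-chromen-3-yl]benzoic acid
Product: 13 3-[2-(4-isopropoxyphenyl)-5,7-dimethoxy-4-oxo-4H-chromen-3-yl]-4-methoxybenzoic acid, via methyl ester 12 (not isolated)
Conditions: MeI (3 equiv), K2CO3, DMF, rt; evaporate excess MeI; then LiOH, THF/H2O, 40 °C; aq. HCl
Reagents that add atoms: iodomethane, CI; lithium hydroxide, [Li+].[OH-]
Why: Exhaustive SN2 methylation of phenoxide and carboxylate (Williamson etherification and carboxylate alkylation) followed by saponification of the methyl ester only; the aryl methyl ether is inert to hydroxide, so in net the sulfonate oxygen has become the ring E methoxy group.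

Step 9
Reactants: 14 2,4,6-trihydroxyacetophenone
Product: 15 1-(2-hydroxy-4,6-diisopropoxyphenyl)ethanone
Conditions: 2-bromopropane (2.3 equiv), K2CO3, DMF, 55 °C
Reagents that add atoms: 2-bromopropane, CC(C)Br
Why: Regioselective Williamson etherification; the para hydroxyl and one ortho hydroxyl are alkylated, while the last ortho hydroxyl is held in a hydrogen bond to the acetyl carbonyl and reacts much more slowly.

Step 10
Reactants: 13 3-[2-(4-isopropoxyphenyl)-5,7-dimethoxy-4-oxo-4H-chromen-3-yl]-4-methoxybenzoic acid; 15 1-(2-hydroxy-4,6-diisopropoxyphenyl)ethanone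
Product: 16 2-acetyl-3,5-diisopropoxyphenyl 3-[2-(4-isopropoxyphenyl)-5,7-dimethoxy-4-oxo-4H-chromen-3-yl]-4-methoxybenzoate
Conditions: EDCI·HCl, DMAP, CH2Cl2, rt
Reagents that add atoms: none
Why: Steglich esterification; the acylpyridinium ion formed from the O-acylisourea is electrophilic enough to acylate the chelated, flanked phenol.

Step 11
Reactants: 16 2-acetyl-3,5-diisopropoxyphenyl 3-[2-(4-isopropoxyphenyl)-5,7-dimethoxy-4-oxo-4H-chromen-3-yl]-4-methoxybenzoate
Product: 18 3-[5-(5,7-diisopropoxy-4-oxo-4H-chromen-2-yl)-2-methoxyphenyl]-2-(4-isopropoxyphenyl)-5,7-dimethoxy-4H-chromen-4-one, via diketone 17 (not isolated)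
Conditions: KOtBu (2.5 equiv), THF, 0 °C to rt; AcOH quench, concentrate; then TsOH·H2O (cat.), toluene, 90 °C
Reagents that add atoms: none
Why: Baker-Venkataraman rearrangement; the methyl ketone enolate takes the aroyl group from the neighbouring phenol oxygen through a six-membered transition state to give the phenoxide of the 1,3-diketone, and acid then closes ring F by attack of the phenol on the aryl ketone carbonyl and loss of water. Ring C has no acidic hydrogen and isopropyl ethers tolerate catalytic sulfonic acid.

Step 12
Reactants: 18 3-[5-(5,7-diisopropoxy-4-oxo-4H-chromen-2-yl)-2-methoxyphenyl]-2-(4-isopropoxyphenyl)-5,7-dimethoxy-4H-chromen-4-one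
Product: 19 3-[5-(5,7-dihydroxy-4-oxo-4H-chromen-2-yl)-2-methoxyphenyl]-5-hydroxy-2-(4-hydroxyphenyl)-7-methoxy-4H-chromen-4-one (CNP0288914.0)
Conditions: BCl3 (1 M in CH2Cl2, excess), CH2Cl2, −78 °C to 0 °C; then MeOH, H2O
Reagents that add atoms: none
Why: Lewis acid ether cleavage with chelation control; BCl3 removes the three secondary isopropyl groups as 2-chloropropane and also the 5-methyl group of unit 1, because boron bridges C4=O and O5 in a six-membered chelate and delivers chloride to that methyl. The non-chelated 7-methoxy group and the ring E methoxy group should remain at or below 0 °C.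

## Compound list

1 | 4-iodophenol | Oc1ccc(I)cc1 | starting material
2 | 1-iodo-4-isopropoxybenzene | CC(C)Oc1ccc(I)cc1 | intermediate
3 | trimethyl{[4-(propan-2-yloxy)phenyl]ethynyl}silane | CC(C)Oc1ccc(C#C[Si](C)(C)C)cc1 | intermediate
4 | 1-ethynyl-4-isopropoxybenzene | CC(C)Oc1ccc(C#C)cc1 | intermediate
5 | methyl 4-hydroxy-3-iodobenzoate | COC(=O)c1ccc(O)c(I)c1 | starting material
6 | methyl 3-iodo-4-(tosyloxy)benzoate | COC(=O)c1ccc(OS(=O)(=O)c2ccc(C)cc2)c(I)c1 | intermediate
7 | methyl 3-[(4-isopropoxyphenyl)ethynyl]-4-(tosyloxy)benzoate | COC(=O)c1ccc(OS(=O)(=O)c2ccc(C)cc2)c(C#Cc2ccc(OC(C)C)cc2)c1 | intermediate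
8 | 2,4,6-trimethoxybenzoic acid | COc1cc(OC)c(C(=O)O)c(OC)c1 | starting material
9 | 2,4,6-trimethoxybenzoyl chloride | COc1cc(OC)c(C(Cl)=O)c(OC)c1 | intermediate
10 | methyl 3-[2-(4-isopropoxyphenyl)-5,7-dimethoxy-4-oxo-4H-chromen-3-yl]-4-(tosyloxy)benzoate | COc1cc(OC)c2c(=O)c(-c3cc(C(=O)OC)ccc3OS(=O)(=O)c3ccc(C)cc3)c(-c3ccc(OC(C)C)cc3)oc2c1 | intermediate
11 | 4-hydroxy-3-[2-(4-isopropoxyphenyl)-5,7-dimethoxy-4-oxo-4H-chromen-3-yl]benzoic acid | COc1cc(OC)c2c(=O)c(-c3cc(C(=O)O)ccc3O)c(-c3ccc(OC(C)C)cc3)oc2c1 | intermediate
12 | methyl 3-[2-(4-isopropoxyphenyl)-5,7-dimethoxy-4-oxo-4H-chromen-3-yl]-4-methoxybenzoate | COc1cc(OC)c2c(=O)c(-c3cc(C(=O)OC)ccc3OC)c(-c3ccc(OC(C)C)cc3)oc2c1 | intermediate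
13 | 3-[2-(4-isopropoxyphenyl)-5,7-dimethoxy-4-oxo-4H-chromen-3-yl]-4-methoxybenzoic acid | COc1cc(OC)c2c(=O)c(-c3cc(C(=O)O)ccc3OC)c(-c3ccc(OC(C)C)cc3)oc2c1 | intermediate
14 | 2,4,6-trihydroxyacetophenone | CC(=O)c1c(O)cc(O)cc1O | starting material
15 | 1-(2-hydroxy-4,6-diisopropoxyphenyl)ethanone | CC(=O)c1c(O)cc(OC(C)C)cc1OC(C)C | intermediate
16 | 2-acetyl-3,5-diisopropoxyphenyl 3-[2-(4-isopropoxyphenyl)-5,7-dimethoxy-4-oxo-4H-chromen-3-yl]-4-methoxybenzoate | COc1cc(OC)c2c(=O)c(-c3cc(C(=O)Oc4cc(OC(C)C)cc(OC(C)C)c4C(C)=O)ccc3OC)c(-c3ccc(OC(C)C)cc3)oc2c1 | intermediate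
17 | 1-(2-hydroxy-4,6-diisopropoxyphenyl)-3-{3-[2-(4-isopropoxyphenyl)-5,7-dimethoxy-4-oxo-4H-chromen-3-yl]-4-methoxyphenyl}propane-1,3-dione | COc1cc(OC)c2c(=O)c(-c3cc(C(=O)CC(=O)c4c(O)cc(OC(C)C)cc4OC(C)C)ccc3OC)c(-c3ccc(OC(C)C)cc3)oc2c1 | intermediate
18 | 3-[5-(5,7-diisopropoxy-4-oxo-4H-chromen-2-yl)-2-methoxyphenyl]-2-(4-isopropoxyphenyl)-5,7-dimethoxy-4H-chromen-4-one | COc1cc(OC)c2c(=O)c(-c3cc(-c4cc(=O)c5c(OC(C)C)cc(OC(C)C)cc5o4)ccc3OC)c(-c3ccc(OC(C)C)cc3)oc2c1 | intermediate
19 | 3-[5-(5,7-dihydroxy-4-oxo-4H-chromen-2-yl)-2-methoxyphenyl]-5-hydroxy-2-(4-hydroxyphenyl)-7-methoxy-4H-chromen-4-one (CNP0288914.0) | COc1cc(O)c2c(=O)c(-c3cc(-c4cc(=O)c5c(O)cc(O)cc5o4)ccc3OC)c(-c3ccc(O)cc3)oc2c1 | target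

## Step count and risk assessment

Total step count: 12. Longest linear sequence: 9 steps (steps 1, 2, 4, 6, 7, 8, 10, 11, 12, from 4-iodophenol).

**Step 6 (key step).** Three things are most likely to go wrong:
- The acylation may be sluggish because three methoxy groups stabilise the acylium ion, so 9 decomposes before it reacts.
- The regiochemistry of acylation may leak.
- The Lewis acid may dealkylate the ring B isopropyl ether, exposing a phenol that step 8 would methylate irreversibly. Any such phenol would have to be re-isopropylated before step 7.

The fallback changes the order of bond formation and sets out from 9 and 4. Acyl Sonogashira coupling (PdCl2(PPh3)2, CuI, Et3N, THF, rt) should give 3-(4-isopropoxyphenyl)-1-(2,4,6-trimethoxyphenyl)prop-2-yn-1-one F1. Iodocyclisation with ICl (CH2Cl2, −78 °C to rt), where the methoxy oxygen attacks the iodonium-activated alkyne and chloride removes the methyl group, should give 3-iodo-2-(4-isopropoxyphenyl)-5,7-dimethoxy-4H-chromen-4-one F2. Suzuki-Miyaura coupling of F2 with commercial [2-methoxy-5-(methoxycarbonyl)phenyl]boronic acid F3 (Pd(PPh3)4, K2CO3, dioxane/H2O, 90 °C) comes back to the route at 12, which is saponified as in the second stage of step 8. Ring E then carries its methoxy group from the start, and step 7 and the methylation are not needed.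

**Step 7.** During the warm alkaline S–O cleavage, hydroxide or the freshly unmasked ortho phenoxide of ring E may attack C2 and open the pyranone. The products would be a deoxybenzoin (by retro-Claisen loss of the aroyl group) or a 3-aroylbenzofuran (by re-closure). Cleavage at the hindered sulfonate may also be incomplete.

The fallback changes the protecting group to one that leaves at room temperature and sets out from 5. Tf2O and pyridine should give methyl 3-iodo-4-{[(trifluoromethyl)sulfonyl]oxy}benzoate F4. Coupling with 4 as in step 4 (room temperature, selective for C–I) should give methyl 3-[(4-isopropoxyphenyl)ethynyl]-4-{[(trifluoromethyl)sulfonyl]oxy}benzoate F5. Reaction with 9 and SnCl4 as in step 6 should give methyl 3-[2-(4-isopropoxyphenyl)-5,7-dimethoxy-4-oxo-4H-chromen-3-yl]-4-{[(trifluoromethyl)sulfonyl]oxy}benzoate F6. Aqueous Et4NOH in dioxane at room temperature should cleave the triflate and the ester, and acidification comes back to the route at 11.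

**Step 11.** Cleavage or transesterification of the aryl ester may compete with C-acylation because the acyl group is bulky, and the cyclodehydration may be incomplete.

The fallback replaces the intramolecular acyl transfer by an intermolecular C-acylation and sets out from 13 and 15. Treating 13 with (COCl)2 and catalytic DMF should give 3-[2-(4-isopropoxyphenyl)-5,7-dimethoxy-4-oxo-4H-chromen-3-yl]-4-methoxybenzoyl chloride F7. F7 is added to the dianion of 15 (LiN(SiMe3)2, 3 equiv, THF, −78 °C), which should give 17 directly by Claisen-type acylation of the ketone enolate. The TsOH treatment of step 11 comes back to the route at 18.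

**Step 12.** The chelated 5-methoxy group may be cleaved incompletely under conditions mild enough to spare the other two methyl ethers. If the step is forced, over-demethylation at O7 of unit 1 or at ring E may follow, and partially deprotected boron chelates may precipitate.

The fallback splits the global deprotection into two mechanistically distinct operations and sets out from 18. BCl3 kept between −78 °C and −20 °C should remove only the isopropyl groups and give 3-[5-(5,7-dihydroxy-4-oxo-4H-chromen-2-yl)-2-methoxyphenyl]-2-(4-hydroxyphenyl)-5,7-dimethoxy-4H-chromen-4-one F8. Any 19 formed alongside is harmless. AlCl3 in MeCN at 60 °C, which demethylates only ethers chelated to a carbonyl, then comes back to the route at 19.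

## Further compounds

F1 | step 6 | 3-(4-isopropoxyphenyl)-1-(2,4,6-trimethoxyphenyl)prop-2-yn-1-one | COc1cc(OC)c(C(=O)C#Cc2ccc(OC(C)C)cc2)c(OC)c1
F2 | step 6 | 3-iodo-2-(4-isopropoxyphenyl)-5,7-dimethoxy-4H-chromen-4-one | COc1cc(OC)c2c(=O)c(I)c(-c3ccc(OC(C)C)cc3)oc2c1
F3 | step 6 | [2-methoxy-5-(methoxycarbonyl)phenyl]boronic acid (purchased) | COC(=O)c1ccc(OC)c(B(O)O)c1
F4 | step 7 | methyl 3-iodo-4-{[(trifluoromethyl)sulfonyl]oxy}benzoate | COC(=O)c1ccc(OS(=O)(=O)C(F)(F)F)c(I)c1
F5 | step 7 | methyl 3-[(4-isopropoxyphenyl)ethynyl]-4-{[(trifluoromethyl)sulfonyl]oxy}benzoate | COC(=O)c1ccc(OS(=O)(=O)C(F)(F)F)c(C#Cc2ccc(OC(C)C)cc2)c1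
F6 | step 7 | methyl 3-[2-(4-isopropoxyphenyl)-5,7-dimethoxy-4-oxo-4H-chromen-3-yl]-4-{[(trifluoromethyl)sulfonyl]oxy}benzoate | COc1cc(OC)c2c(=O)c(-c3cc(C(=O)OC)ccc3OS(=O)(=O)C(F)(F)F)c(-c3ccc(OC(C)C)cc3)oc2c1
F7 | step 11 | 3-[2-(4-isopropoxyphenyl)-5,7-dimethoxy-4-oxo-4H-chromen-3-yl]-4-methoxybenzoyl chloride | COc1cc(OC)c2c(=O)c(-c3cc(C(Cl)=O)ccc3OC)c(-c3ccc(OC(C)C)cc3)oc2c1
F8 | step 12 | 3-[5-(5,7-dihydroxy-4-oxo-4H-chromen-2-yl)-2-methoxyphenyl]-2-(4-hydroxyphenyl)-5,7-dimethoxy-4H-chromen-4-one | COc1cc(OC)c2c(=O)c(-c3cc(-c4cc(=O)c5c(O)cc(O)cc5o4)ccc3OC)c(-c3ccc(O)cc3)oc2c1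
A1 | alternative 1 | 2-acetyl-3,5-bis(benzyloxy)phenyl 3-(2-{2-[4-(benzyloxy)benzoyloxy]-6-(benzyloxy)-4-methoxyphenyl}-2-oxoethyl)-4-methoxybenzoate | COc1cc(OCc2ccccc2)c(C(=O)Cc2cc(C(=O)Oc3cc(OCc4ccccc4)cc(OCc4ccccc4)c3C(C)=O)ccc2OC)c(OC(=O)c2ccc(OCc3ccccc3)cc2)c1
A2 | alternative 1 | tetra-O-benzyl ether of the target | COc1cc(OCc2ccccc2)c2c(=O)c(-c3cc(-c4cc(=O)c5c(OCc6ccccc6)cc(OCc6ccccc6)cc5o4)ccc3OC)c(-c3ccc(OCc4ccccc4)cc3)oc2c1
A3 | alternative 2 | methyl (E)-9-{3-[5-(benzyloxy)-2-(4-benzyloxyphenyl)-7-methoxy-4-oxo-4H-chromen-3-yl]-4-methoxyphenyl}-3,5,7-trioxonon-8-enoate | COC(=O)CC(=O)CC(=O)CC(=O)/C=C/c1ccc(OC)c(-c2c(-c3ccc(OCc4ccccc4)cc3)oc3cc(OC)cc(OCc4ccccc4)c3c2=O)c1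
A4 | alternative 2 | 2',4',6'-trihydroxychalcone carrying benzyl-protected unit 1 on ring E | O=C(/C=C/c1ccc(OC)c(-c2c(-c3ccc(OCc4ccccc4)cc3)oc3cc(OC)cc(OCc4ccccc4)c3c2=O)c1)c1c(O)cc(O)cc1O
A5 | alternative 3 | (E)-3-(4-benzyloxyphenyl)-2-[2-methoxy-5-(methoxycarbonyl)phenyl]acrylic acid | OC(=O)/C(=C/c1ccc(OCc2ccccc2)cc1)c1cc(C(=O)OC)ccc1OC
A6 | alternative 3 | 3,5-dimethoxy-2-(trimethylsilyl)phenyl trifluoromethanesulfonate | COc1cc(OC)c([Si](C)(C)C)c(OS(=O)(=O)C(F)(F)F)c1
A7 | alternative 3 | methyl 3-[trans-2-(4-benzyloxyphenyl)-5,7-dimethoxy-4-oxochroman-3-yl]-4-methoxybenzoate, racemic, one enantiomer written | O=C1c2c(OC)cc(OC)cc2O[C@H](c2ccc(OCc3ccccc3)cc2)[C@H]1c4cc(C(=O)OC)ccc4OC
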